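**Retrosynthetic overview**

- The lactone ring (ring B: O1, C2, C3, C4, C4a, C8a) is closed last, by lactonisation of a 2,4-dihydroxyphenyl propanoate; the two catechol benzyl ethers are removed in the final step.
- The strategy rests on ring A (C4a, C5, C6, C7, C8, C8a): its oxygens at C7 and C8a are 1,3-related, so the arene is built as a cyclohexane-1,3-dione and aromatised afterwards.
- Key disconnection of ring A: C5–C6 (Michael addition) and C8–C8a (Claisen condensation). This splits it into a methyl ketone (C8, C7, C6 with the arylethyl chain) and a 2-methylidene-3-arylglutarate (C5, C4a, C8a with the C4 stereocentre and the C3–C2 ester arm).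
- The ketone carries a phenylsulfanyl group on the future C6. It makes that carbon the Michael donor, leaves only the methyl group for the Claisen closure, and later departs as the sulfoxide across C5–C6, so aromatisation needs no dehydrogenation that could run through C4.
- The glutarate comes from 3,4-bis(benzyloxy)benzaldehyde and methyl acrylate (Morita–Baylis–Hillman adduct, carbonate, cinchona-catalysed allylic alkylation with malonate that sets C4, demethoxycarbonylation). Ring order: A as dione, A aromatised, then B.

Key step: step 6

Numbering: ring atoms are numbered as in the chromen-2-one of the target (O1, C2 to C8a).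

Catalyst: in step 3 the cinchona pseudoenantiomer is chosen so that the (R)-adduct is formed.

Remark on the sulfur group: without it, the regiochemistry would rest on a small thermodynamic enolate preference, and the dione would need an oxidative dehydrogenation in which a metal enolate at C4a can lose the exocyclic C4 hydrogen and erase the stereocentre.

Remark on descriptors: the C4 carbon reads S in the Michael adduct and in the two diones of steps 6 and 7 only because C4a ranks below the aryl group while it is sp3. The spatial arrangement is the same throughout.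

**Route**

Step 1
Reactants: 1 3,4-bis(benzyloxy)benzaldehyde; 2 methyl acrylate
Product: 3 methyl 2-{[3,4-bis(benzyloxy)phenyl](hydroxy)methyl}prop-2-enoate (racemic)
Conditions: DABCO (1,4-diazabicyclo[2.2.2]octane, 1 equiv), excess 2, MeOH, rt, prolonged reaction time
Reagents that add atoms: none
Why: Morita–Baylis–Hillman reaction, in which the amine adds to the acrylate and the resulting enolate adds to the aldehyde; the electron-rich aldehyde reacts slowly, which a full equivalent of amine in a protic medium offsets, and a racemate suffices because step 3 is enantioconvergent.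

Step 2
Reactants: 3 methyl 2-{[3,4-bis(benzyloxy)phenyl](hydroxy)methyl}prop-2-enoate
Product: 4 methyl 2-{[3,4-bis(benzyloxy)phenyl][(tert-butoxycarbonyl)oxy]methyl}prop-2-enoate (racemic)
Conditions: Boc2O, DMAP (4-(dimethylamino)pyridine, cat.), CH2Cl2, 0 °C → rt
Reagents that add atoms: di-tert-butyl dicarbonate, CC(C)(C)OC(=O)OC(=O)OC(C)(C)C
Why: DMAP-catalysed O-acylation of the secondary allylic alcohol gives the tert-butyl carbonate, a leaving group that releases its own base (tert-butoxide after loss of CO2) in step 3.

Step 3
Reactants: 4 methyl 2-{[3,4-bis(benzyloxy)phenyl][(tert-butoxycarbonyl)oxy]methyl}prop-2-enoate; 5 dimethyl malonate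
Product: 6 trimethyl (2R)-2-[3,4-bis(benzyloxy)phenyl]but-3-ene-1,1,3-tricarboxylate
Conditions: (DHQD)2PHAL or (DHQ)2PHAL (hydroquinidine or hydroquinine 1,4-phthalazinediyl diether, 10 mol%; whichever gives the (R)-adduct), toluene, rt → 40 °C
Reagents that add atoms: none
Why: Lewis-base-catalysed asymmetric allylic alkylation (SN2′–SN2′), in which the quinuclidine nitrogen displaces the carbonate with allylic transposition, the released tert-butoxide deprotonates the malonate, and the malonate attacks the benzylic terminus of the ammonium-bound allyl unit on the face left open by the alkaloid, which sets C4 and lets both enantiomers of 4 converge on one product.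

Step 4
Reactants: 6 trimethyl (2R)-2-[3,4-bis(benzyloxy)phenyl]but-3-ene-1,1,3-tricarboxylate
Product: 7 dimethyl (3R)-3-[3,4-bis(benzyloxy)phenyl]-2-methylidenepentanedioate
Conditions: LiCl, H2O, DMSO, 130 °C
Reagents that add atoms: none
Why: Krapcho demethoxycarbonylation, in which chloride demethylates one ester of the geminal pair, the carboxylate loses CO2 and water protonates the enolate, while the isolated acrylate ester and the C4 centre (no base present, C4–H not conjugated with a carbonyl) should be unaffected.

Step 5
Reactants: 8 1-(phenylsulfanyl)propan-2-one; 9 4-(2-bromoethyl)-1,2-dimethoxybenzene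
Product: 10 5-(3,4-dimethoxyphenyl)-3-(phenylsulfanyl)pentan-2-one (racemic)
Conditions: NaH, THF/DMF, 0 °C → rt (slight excess of 8)
Reagents that add atoms: none
Why: Enolate C-alkylation (SN2), in which the methylene flanked by sulfur and carbonyl is by far the most acidic site of 8 and its soft enolate is alkylated there by the primary bromide.

Step 6
Reactants: 7 dimethyl (3R)-3-[3,4-bis(benzyloxy)phenyl]-2-methylidenepentanedioate; 10 5-(3,4-dimethoxyphenyl)-3-(phenylsulfanyl)pentan-2-one
Product: 12 methyl (3S)-3-[3,4-bis(benzyloxy)phenyl]-3-{5-[2-(3,4-dimethoxyphenyl)ethyl]-2,4-dioxo-5-(phenylsulfanyl)cyclohexyl}propanoate (ring diastereomers; largely enolised), via Michael adduct 11 (not isolated)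
Conditions: 10, KOtBu (1.1 equiv), THF, 0 °C; add 7; then KOtBu (1.1 equiv), 0 °C → rt; aq. HCl
Reagents that add atoms: none
Why: The potassium enolate of 10, preformed and too weakly basic to deprotonate 7, adds through its sulfur-bearing carbon to the unhindered methylene terminus of the acrylate (Michael addition, C5–C6), a regiocontrol long used with 2-(arylsulfanyl) ketones; because C6 is then fully substituted, the only ketone enolate left is that of the methyl group, which attacks the ring ester in a Claisen (Dieckmann-type) acyl substitution (C8–C8a). This closure is 6-exo-trig and is driven to completion by deprotonation of the 1,3-dione, whereas the side-chain ester could only close an eight-membered ring from the methyl carbon. The closest known reaction type is the consecutive Michael–Claisen synthesis of cyclohexane-1,3-diones from methyl ketones and acrylates. The two new stereocentres (C6 and C4a) are formed without control and need none, since both become sp2 carbons of the arene in step 7. The C4 stereocentre should survive because its hydrogen is conjugated with neither ester and the second charge of base is added only after 7 has been consumed, so base-induced migration of the double bond into conjugation with the aryl group has no opportunity.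

Step 7
Reactants: 12 methyl (3S)-3-[3,4-bis(benzyloxy)phenyl]-3-{5-[2-(3,4-dimethoxyphenyl)ethyl]-2,4-dioxo-5-(phenylsulfanyl)cyclohexyl}propanoate
Product: 14 methyl (3R)-3-[3,4-bis(benzyloxy)phenyl]-3-{5-[2-(3,4-dimethoxyphenyl)ethyl]-2,4-dihydroxyphenyl}propanoate, via sulfinyl dione 13 (not isolated)
Conditions: mCPBA (1.0 equiv), CH2Cl2, −78 °C; then P(OMe)3, toluene, 60 °C
Reagents that add atoms: none
Why: Sulfoxide syn-elimination (dehydrosulfenylation), in which low-temperature oxidation at sulfur outpaces oxidation of the enol or the arenes, the sulfoxide then loses benzenesulfenic acid thermally across C5–C6 (or into the side chain) with the phosphite as scavenger, and the resulting enedione is only a keto tautomer or prototropic isomer of the resorcinol, so aromatisation follows without any oxidant reaching C4; any lactone 15 formed here is carried into step 8.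

Step 8
Reactants: 14 methyl (3R)-3-[3,4-bis(benzyloxy)phenyl]-3-{5-[2-(3,4-dimethoxyphenyl)ethyl]-2,4-dihydroxyphenyl}propanoate
Product: 15 (4R)-4-[3,4-bis(benzyloxy)phenyl]-6-[2-(3,4-dimethoxyphenyl)ethyl]-7-hydroxy-3,4-dihydro-2H-chromen-2-one
Conditions: TsOH·H2O (cat.), toluene, 80 °C
Reagents that add atoms: none
Why: Acid-catalysed lactonisation (intramolecular transesterification), in which only the C8a hydroxyl is ortho to the propanoate chain and can close a six-membered ring, so the C7 hydroxyl stays free and the non-enolisable C4 centre is untouched.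

Step 9
Reactants: 15 (4R)-4-[3,4-bis(benzyloxy)phenyl]-6-[2-(3,4-dimethoxyphenyl)ethyl]-7-hydroxy-3,4-dihydro-2H-chromen-2-one
Product: 16 (4R)-4-(3,4-dihydroxyphenyl)-6-[2-(3,4-dimethoxyphenyl)ethyl]-7-hydroxy-3,4-dihydro-2H-chromen-2-one (CNP0376539.1)
Conditions: H2 (1 atm), Pd/C (palladium on carbon, 10% Pd), EtOAc/THF, rt
Reagents that add atoms: none
Why: Catalytic hydrogenolysis of the two benzyl aryl ethers, under neutral conditions that leave the lactone, the methyl ethers and the doubly benzylic C4 carbon intact, in a non-nucleophilic solvent so that the aryl ester is not opened.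

**Compound list**

1 | 3,4-bis(benzyloxy)benzaldehyde | O=Cc1ccc(OCc2ccccc2)c(OCc2ccccc2)c1 | starting material
2 | methyl acrylate | C=CC(=O)OC | starting material
3 | methyl 2-{[3,4-bis(benzyloxy)phenyl](hydroxy)methyl}prop-2-enoate (racemic) | COC(=O)C(=C)C(O)c1ccc(OCc2ccccc2)c(OCc2ccccc2)c1 | intermediate
4 | methyl 2-{[3,4-bis(benzyloxy)phenyl][(tert-butoxycarbonyl)oxy]methyl}prop-2-enoate (racemic) | COC(=O)C(=C)C(OC(=O)OC(C)(C)C)c1ccc(OCc2ccccc2)c(OCc2ccccc2)c1 | intermediate
5 | dimethyl malonate | COC(=O)CC(=O)OC | starting material
6 | trimethyl (2R)-2-[3,4-bis(benzyloxy)phenyl]but-3-ene-1,1,3-tricarboxylate | COC(=O)C(C(=O)OC)[C@H](c1ccc(OCc2ccccc2)c(OCc2ccccc2)c1)C(=C)C(=O)OC | intermediate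
7 | dimethyl (3R)-3-[3,4-bis(benzyloxy)phenyl]-2-methylidenepentanedioate | COC(=O)C[C@H](c1ccc(OCc2ccccc2)c(OCc2ccccc2)c1)C(=C)C(=O)OC | intermediate
8 | 1-(phenylsulfanyl)propan-2-one | CC(=O)CSc1ccccc1 | starting material
9 | 4-(2-bromoethyl)-1,2-dimethoxybenzene | COc1ccc(CCBr)cc1OC | starting material
10 | 5-(3,4-dimethoxyphenyl)-3-(phenylsulfanyl)pentan-2-one (racemic) | CC(=O)C(CCc1ccc(OC)c(OC)c1)Sc1ccccc1 | intermediate
11 | dimethyl (3S)-2-[2-acetyl-4-(3,4-dimethoxyphenyl)-2-(phenylsulfanyl)butyl]-3-[3,4-bis(benzyloxy)phenyl]pentanedioate (diastereomers at the two other centres) | COC(=O)C[C@H](c1ccc(OCc2ccccc2)c(OCc2ccccc2)c1)C(CC(CCc1ccc(OC)c(OC)c1)(Sc1ccccc1)C(C)=O)C(=O)OC | intermediate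
12 | methyl (3S)-3-[3,4-bis(benzyloxy)phenyl]-3-{5-[2-(3,4-dimethoxyphenyl)ethyl]-2,4-dioxo-5-(phenylsulfanyl)cyclohexyl}propanoate (ring diastereomers) | COC(=O)C[C@H](c1ccc(OCc2ccccc2)c(OCc2ccccc2)c1)C1CC(CCc2ccc(OC)c(OC)c2)(Sc2ccccc2)C(=O)CC1=O | intermediate
13 | methyl (3S)-3-{5-(benzenesulfinyl)-5-[2-(3,4-dimethoxyphenyl)ethyl]-2,4-dioxocyclohexyl}-3-[3,4-bis(benzyloxy)phenyl]propanoate (diastereomers) | COC(=O)C[C@H](c1ccc(OCc2ccccc2)c(OCc2ccccc2)c1)C1CC(CCc2ccc(OC)c(OC)c2)(S(=O)c2ccccc2)C(=O)CC1=O | intermediate
14 | methyl (3R)-3-[3,4-bis(benzyloxy)phenyl]-3-{5-[2-(3,4-dimethoxyphenyl)ethyl]-2,4-dihydroxyphenyl}propanoate | COC(=O)C[C@H](c1ccc(OCc2ccccc2)c(OCc2ccccc2)c1)c1cc(CCc2ccc(OC)c(OC)c2)c(O)cc1O | intermediate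
15 | (4R)-4-[3,4-bis(benzyloxy)phenyl]-6-[2-(3,4-dimethoxyphenyl)ethyl]-7-hydroxy-3,4-dihydro-2H-chromen-2-one | COc1ccc(CCc2cc3c(cc2O)OC(=O)C[C@@H]3c2ccc(OCc4ccccc4)c(OCc4ccccc4)c2)cc1OC | intermediate
16 | (4R)-4-(3,4-dihydroxyphenyl)-6-[2-(3,4-dimethoxyphenyl)ethyl]-7-hydroxy-3,4-dihydro-2H-chromen-2-one | COc1ccc(CCc2cc3c(cc2O)OC(=O)C[C@@H]3c2ccc(O)c(O)c2)cc1OC | target

**Step count and risks**

Total steps: 9. Longest linear sequence: 8 steps (1 → 3 → 4 → 6 → 7 → 12 → 14 → 15 → 16).

Step 6 (key step). What may go wrong is steric retardation of the conjugate addition at the fully substituted, sulfur-bearing carbon: the addition stalls or reverts, and the ring closure then has too little adduct to work on. The fallback sets out from 7 and uses a sulfur-free, less hindered donor. The ketone 5-(3,4-dimethoxyphenyl)pentan-2-one F1 is made from commercial 4-(3,4-dimethoxyphenyl)butanoic acid and CH3Li. Its equilibrating potassium enolates (KOtBu, THF, −10 °C) are treated slowly with 7; the more substituted enolate should add through its secondary carbon and the methyl group then closes the ring, giving the sulfur-free dione methyl (3S)-3-[3,4-bis(benzyloxy)phenyl]-3-{5-[2-(3,4-dimethoxyphenyl)ethyl]-2,4-dioxocyclohexyl}propanoate F2. F2 is dehydrogenated with catalytic Pd(O2CCF3)2, 2-(dimethylamino)pyridine and TsOH under O2 in DMSO at 80 °C, and the fallback comes back to the route at 14. The price is regiocontrol by enolate equilibrium alone and an aromatisation without positional control, so the enantiomeric purity of 14 would have to be checked.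

Step 7. What may go wrong is competing oxidation: attack of the peracid on the enolised dione or the electron-rich rings, or over-oxidation at sulfur to the sulfone, which cannot eliminate. The fallback sets out from 10 and moves the oxidation ahead of the annulation. NaIO4 in aqueous methanol at 0 °C should convert 10 into 3-(benzenesulfinyl)-5-(3,4-dimethoxyphenyl)pentan-2-one F3. Its potassium enolate is added to 7 at 0 °C to give the sulfinyl Michael adduct dimethyl (3S)-2-[2-acetyl-2-(benzenesulfinyl)-4-(3,4-dimethoxyphenyl)butyl]-3-[3,4-bis(benzyloxy)phenyl]pentanedioate F4, which is closed with further KOtBu at 0 °C, kept cold to avoid premature elimination. The fallback comes back to the route at 13, which is warmed with P(OMe)3 as in step 7. No oxidant then meets the dione or the resorcinol.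

Step 3. What may go wrong is insufficient facial discrimination in the attack of the malonate on the alkaloid-bound allyl ammonium ion, or substitution without the second transposition, which gives the achiral linear isomer. The fallback sets out from 4 and replaces asymmetric catalysis by resolution. With DABCO as achiral Lewis base the same alkylation with 5 gives racemic trimethyl 2-[3,4-bis(benzyloxy)phenyl]but-3-ene-1,1,3-tricarboxylate F5. The Krapcho reaction of step 4 then gives racemic dimethyl 3-[3,4-bis(benzyloxy)phenyl]-2-methylidenepentanedioate F6. Preparative chromatography on a chiral stationary phase separates the enantiomers, and the (R)-enantiomer is 7, where the fallback comes back to the route.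

**Further compounds**

F1 | step 6 | 5-(3,4-dimethoxyphenyl)pentan-2-one | CC(=O)CCCc1ccc(OC)c(OC)c1
F2 | step 6 | methyl (3S)-3-[3,4-bis(benzyloxy)phenyl]-3-{5-[2-(3,4-dimethoxyphenyl)ethyl]-2,4-dioxocyclohexyl}propanoate | COC(=O)C[C@H](c1ccc(OCc2ccccc2)c(OCc2ccccc2)c1)C1CC(CCc2ccc(OC)c(OC)c2)C(=O)CC1=O
F3 | step 7 | 3-(benzenesulfinyl)-5-(3,4-dimethoxyphenyl)pentan-2-one | CC(=O)C(CCc1ccc(OC)c(OC)c1)S(=O)c1ccccc1
F4 | step 7 | dimethyl (3S)-2-[2-acetyl-2-(benzenesulfinyl)-4-(3,4-dimethoxyphenyl)butyl]-3-[3,4-bis(benzyloxy)phenyl]pentanedioate | COC(=O)C[C@H](c1ccc(OCc2ccccc2)c(OCc2ccccc2)c1)C(CC(CCc1ccc(OC)c(OC)c1)(S(=O)c1ccccc1)C(C)=O)C(=O)OC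
F5 | step 3 | racemic trimethyl 2-[3,4-bis(benzyloxy)phenyl]but-3-ene-1,1,3-tricarboxylate | COC(=O)C(C(=O)OC)C(c1ccc(OCc2ccccc2)c(OCc2ccccc2)c1)C(=C)C(=O)OC
F6 | step 3 | racemic dimethyl 3-[3,4-bis(benzyloxy)phenyl]-2-methylidenepentanedioate | COC(=O)CC(c1ccc(OCc2ccccc2)c(OCc2ccccc2)c1)C(=C)C(=O)OC
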